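All constants are those of an exercise.

In a one-step world, substrate and coupling partner give first product and stop there, so the yield is the conversion; in this scheme the product is consumed as well.

| setting | theta | beta | gamma |
|---|---|---|---|
| substrate | 0.14 M | 0.14 M | 0.14 M |
| coupling partner | 1.30 equiv | 1.30 equiv | 1.30 equiv |
| temperature | 100 °C | 60 °C | 80 °C |
| time | 6.0 h | 6.0 h | 6.0 h |

    substrate + coupling partner → first product (k1 = 0.257 M⁻¹ min⁻¹, Ea1 = 71.0 kJ mol⁻¹)
    coupling partner + first product → bis adduct (k2 = 0.0903 M⁻¹ min⁻¹, Ea2 = 89.0 kJ mol⁻¹)
    coupling partner + bis adduct → tris adduct (k3 = 0.555 M⁻¹ min⁻¹, Ea3 = 57.0 kJ mol⁻¹)
    coupling partner + tris adduct → tetra adduct (k4 = 0.148 M⁻¹ min⁻¹, Ea4 = 83.0 kJ mol⁻¹)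
    (constants at 100 °C)

- at 100 °C the constants are as listed, elsewhere as the activation energies make them

- the best flask by amount of first product, in percent of the substrate charged; "all alike" if 1.5 percentage points covers them all (theta / beta / gamma / all alike)
- amount of first product at the end, in percent of the substrate charged, theta
- amount of first product at the end, in percent of the substrate charged, beta
- amount of first product at the end, in percent of the substrate charged, gamma

Divide the rate of the second step by that of the first: [coupling partner] cancels. Let x be the fraction of substrate left and s the second constant over the first, the selectivity factor at that temperature. Integrating gives first product, as a fraction of the substrate charged, as (x^s − x)/(1 − s), a curve with no partner in it. The partner and the clock set how far along it a flask travels. The peak of that curve is s^(s/(1 − s)), reached at x = s^(1/(1 − s)). For theta, s is 0.351 and the peak 56.7%; for gamma, s is 0.253 and the peak 62.8%. For beta, s is 0.175, which gives 69.1%: this peak is the selectivity ceiling.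

Now take the cold end, beta. Run the first step by itself, with the partner falling one for one. The product of constant, [substrate] at the start and time is 0.830, which leaves x = 44.9%. The real partner falls faster, so the real x lies higher, and this x stands on the rising side of the curve. That gives a roof of 50.9%, lower than the ceiling. For a floor, send all that passes first product on to tetra adduct. The partner then burns at most 1.23 per substrate converted, x rises to 47.3%, and the curve gives 49.0%. My hand reaches no floor for theta or gamma. I commit to gamma, whose ceiling stands above the roofs of the other two.

The forecast names gamma, with 56.5% in theta, 50% in beta and 61% in gamma, saying of gamma that “it sits near the maximum of first product”. Its beta lies inside my bracket, and its theta and gamma lie under their ceilings.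

The flasks give 56.6% in theta, 50.2% in beta and 62.5% in gamma, so gamma is best. Beta stands inside its bracket, theta stands practically at its ceiling, and gamma stands 0.30 percentage points under its ceiling. Beta ends with 46% of its substrate and 53% of its partner unused. Now charge a neighbour of beta with 3.20 equiv of coupling partner. Its s is unchanged, so the ceiling stays 69.1%, at x = 12.1%. The neighbour gives 69.0%, with 13.1% of its substrate left.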